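**Retrosynthetic overview**
1. The target comes from i-Bu2AlH opening of an eight-membered (Z)-enoate lactone that ties the hydroxypropyl oxygen to the enal carbon; the 1,3-diol is freed from an acetonide just before.
2. The (E,E)-diene comes from Pd coupling of an alkenylzirconocene (from a pent-3-ynyl side chain) with a ring A (E)-vinyl iodide.
3. The lactone comes from an intramolecular Horner–Wadsworth–Emmons reaction on the ring B ketone; the C3 chain from α′-alkylation of a 4-oxy-enone; the tertiary carbinol from hydroxyl-directed epoxidation and β-elimination.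
4. Ring B is formed first, by Birch reductive alkylation of a chiral 5-methoxy-2-methylbenzamide with 5-iodopent-2-yne, which turns the arene into a 1,4-diene carrying the quaternary centre.
5. Ring A is elaborated separately from 2-methylcyclohex-2-enone (asymmetric conjugate methylation, triflate carbonylation, deconjugative protonation, iodo-olefination); the lactone ring is formed last and is temporary.

Ring B atoms are called B1 (quaternary C), B2 (CH with the C3 chain), B3 (C=O, later C=C), B4 and B5 (CH2), B6 (C(Me)O).

Assumptions: 5-iodopent-2-yne, tert-butyl(3-iodopropoxy)dimethylsilane and 2-(diethoxyphosphoryl)propanoic acid are bought; in step 2 the (R)-auxiliary is taken to give the (1R) centre as in the 2-alkylbenzamide series (not checked against data), and its enantiomer would be used if the sense proved opposite.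

**Route**

Step 1
Reactants: 1 5-methoxy-2-methylbenzoic acid; 2 (R)-2-(methoxymethyl)pyrrolidine
Product: 4 (5-methoxy-2-methylphenyl)[(2R)-2-(methoxymethyl)pyrrolidin-1-yl]methanone, via acid chloride 3 (not isolated)
Conditions: (COCl)2, DMF (cat.), CH2Cl2, 0 °C to rt; then 2, Et3N, CH2Cl2, 0 °C to rt
Reagents that add atoms: none
Why: Acid chloride formation and amidation (nucleophilic acyl substitution) is the standard way to acylate a secondary amine with an ortho-substituted benzoic acid; no new stereocentre.

Step 2
Reactants: 4 the benzamide; 5 5-iodopent-2-yne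
Product: 7 [(1R)-5-methoxy-2-methyl-1-(pent-3-yn-1-yl)cyclohexa-2,5-dien-1-yl][(2R)-2-(methoxymethyl)pyrrolidin-1-yl]methanone, via potassium amide enolate 6 (not isolated)
Conditions: K (2.2 equiv), t-BuOH (1.0 equiv), NH3(l)/THF, −78 °C; piperylene; then 5, −78 °C; NH4Cl
Reagents that add atoms: none
Why: Birch reduction of the benzamide gives the cross-conjugated amide enolate 6 (methyl and methoxy stay on the two remaining double bonds), and its C1 alkylation is steered to one face by the potassium-chelated methoxymethylpyrrolidine (asymmetric Birch reductive alkylation), which dearomatises the ring and sets the quaternary centre B1.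

Step 3
Reactants: 7 the diene amide
Product: 9 (5R)-5-(hydroxymethyl)-4-methyl-5-(pent-3-yn-1-yl)cyclohex-3-en-1-one, via dienol ether alcohol 8 (not isolated)
Conditions: LiH2N·BH3 (4 equiv, from H3N·BH3 and n-BuLi), THF, 0 to 23 °C; then 2 M HCl, 0 °C
Reagents that add atoms: water, O
Why: Lithium amidotrihydroborate reduces hindered tertiary amides with C–N cleavage to primary alcohols (amide reduction), and the acidic quench hydrolyses the methyl enol ether to the β,γ-unsaturated ketone without touching B1.

Step 4
Reactants: 9 the keto alcohol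
Product: 11 (4S,5S)-4-hydroxy-5-(hydroxymethyl)-4-methyl-5-(pent-3-yn-1-yl)cyclohex-2-en-1-one, via epoxy ketone 10 (not isolated)
Conditions: VO(acac)2 (5 mol %), t-BuOOH, CH2Cl2, 0 °C to rt; then DBU, rt
Reagents that add atoms: tert-butyl hydroperoxide, CC(C)(C)OO
Why: Vanadium-catalysed hydroxyl-directed epoxidation of the homoallylic alcohol delivers oxygen to the face of CH2OH, and the β,γ-epoxy ketone then opens by E1cB elimination to the γ-hydroxy enone, so the B6 carbinol is set cis to CH2OH.

Step 5
Reactants: 11 the enone diol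
Product: 12 (4aS,8aS)-2,2,8a-trimethyl-4a-(pent-3-yn-1-yl)-4a,5-dihydro-4H-1,3-benzodioxin-6(8aH)-one
Conditions: 2,2-dimethoxypropane, PPTS (cat.), CH2Cl2, rt
Reagents that add atoms: 2,2-dimethoxypropane, COC(C)(C)OC
Why: Acid-catalysed transketalisation of the cis 1,3-diol gives the cis-fused acetonide, which protects both hydroxyls and rigidifies ring B; no new stereocentre.

Step 6
Reactants: 12 the acetonide enone; 13 tert-butyl(3-iodopropoxy)dimethylsilane
Product: 15 (4aS,5S,8aS)-5-[3-(tert-butyldimethylsilyloxy)propyl]-2,2,8a-trimethyl-4a-(pent-3-yn-1-yl)-4a,5-dihydro-4H-1,3-benzodioxin-6(8aH)-one, via lithium dienolate 14 (not isolated)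
Conditions: LiN(i-Pr)2, THF, −78 °C; then 13, DMPU, −78 to −20 °C
Reagents that add atoms: none
Why: The enone has no γ-hydrogen, so kinetic deprotonation gives only the α′ (B2) enolate, and its SN2 alkylation is expected to be axial, anti to the pseudo-axial pentynyl group on B1 and away from the B6 methyl, placing the chain on B2 trans to pentynyl and cis to CH2O.

Step 7
Reactants: 15 the alkylated enone
Product: 17 (4aS,5S,8aS)-5-(3-hydroxypropyl)-2,2,8a-trimethyl-4a-(pent-3-yn-1-yl)tetrahydro-4H-1,3-benzodioxin-6(5H)-one, via saturated ketone silyl ether 16 (not isolated)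
Conditions: [(Ph3P)CuH]6 (0.4 equiv), H2O (2 equiv), THF/benzene, rt; then Bu4NF, THF, 0 °C to rt
Reagents that add atoms: none
Why: The copper hydride hexamer reduces only the enone C=C (conjugate reduction; the alkyne and the B2 centre are untouched), and fluoride then cleaves the silyl ether.

Step 8
Reactants: 17 the hydroxy ketone; 18 2-(diethoxyphosphoryl)propanoic acid
Product: 19 the 2-(diethoxyphosphoryl)propanoate ester of 17 (epimers at the phosphonate carbon)
Conditions: DCC, DMAP (cat.), CH2Cl2, 0 °C to rt
Reagents that add atoms: none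
Why: Steglich esterification acylates the only free (primary) hydroxyl; no ring stereocentre is touched.

Step 9
Reactants: 19 the keto phosphonate
Product: 20 tricyclic (Z)-lactone (eight-membered α,β-unsaturated lactone joining the B2 propyl oxygen to the 2-methylacrylate carbon on B3; acetonide and pentynyl retained)
Conditions: NaH, THF (0.002 M, slow addition), 0 °C to reflux
Reagents that add atoms: none
Why: Intramolecular Horner–Wadsworth–Emmons olefination of the B3 ketone forms the tetrasubstituted alkene, and the eight-membered ring can only hold it with the carbonyl cis to B2, so the (Z) geometry is fixed by the tether.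

Step 10
Reactants: 21 2-methylcyclohex-2-en-1-one
Product: 23 (3R)-2,2,3-trimethylcyclohexan-1-one, via magnesium enolate 22 (not isolated)
Conditions: MeMgBr, Cu(OTf)2 (3 mol %), chiral N-heterocyclic carbene precursor (hydroxyalkyl imidazolinium salt, 4 mol %), Et2O, 0 °C; then MeI, HMPA, 0 °C to rt
Reagents that add atoms: methylmagnesium bromide, C[Mg]Br; methyl iodide, CI
Why: Copper-catalysed asymmetric conjugate addition sets the C3 methyl stereocentre under ligand control, and the regiodefined magnesium enolate is C-methylated to the gem-dimethyl carbon (conjugate addition with enolate trapping).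

Step 11
Reactants: 23 the trimethyl ketone
Product: 25 (3R)-2,2,3,6-tetramethylcyclohexan-1-one (C6 epimers), via lithium enolate 24 (not isolated)
Conditions: LiN(i-Pr)2, THF, −78 °C; then MeI, −78 to 0 °C
Reagents that add atoms: methyl iodide, CI
Why: Only C6 can be enolised, so enolate methylation is regiospecific; the new C6 centre becomes sp2 in the next step and needs no control.

Step 12
Reactants: 25 the tetramethyl ketone
Product: 27 (5R)-2,5,6,6-tetramethylcyclohex-1-en-1-yl trifluoromethanesulfonate, via potassium enolate 26 (not isolated)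
Conditions: KN(SiMe3)2, THF, −78 to 0 °C; then PhNTf2, 0 °C to rt
Reagents that add atoms: N-phenylbis(trifluoromethanesulfonimide), O=S(=O)(N(c1ccccc1)S(=O)(=O)C(F)(F)F)C(F)(F)F
Why: Deprotonation at the only α-hydrogen and O-sulfonylation give the tetrasubstituted enol triflate (enol triflate formation); C5 is untouched.

Step 13
Reactants: 27 the enol triflate
Product: 28 methyl (5R)-2,5,6,6-tetramethylcyclohex-1-ene-1-carboxylate
Conditions: Pd(OAc)2 (5 mol %), PPh3, CO (1 atm), MeOH, Et3N, DMF, 60 °C
Reagents that add atoms: carbon monoxide, [C-]#[O+]; methanol, CO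
Why: Palladium-catalysed alkoxycarbonylation of a vinyl triflate gives the conjugated ester with the carbon that becomes the first side-chain carbon.

Step 14
Reactants: 28 the conjugated ester
Product: 30 methyl (1S,3R)-2,2,3-trimethyl-6-methylidenecyclohexane-1-carboxylate, via lithium dienolate 29 (not isolated)
Conditions: LiN(i-Pr)2, THF/HMPA, −78 °C; then 2,6-di-tert-butyl-4-methylphenol, −78 °C
Reagents that add atoms: none
Why: Chelation-directed γ-deprotonation of the methyl cis to the ester gives the exocyclic dienolate, and kinetic α-protonation by the bulky phenol from the face anti to the axial C2 methyl should leave the ester equatorial and cis to the C3 methyl (deconjugative protonation).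

Step 15
Reactants: 30 the methylidene ester
Product: 31 (1S,3R)-2,2,3-trimethyl-6-methylidenecyclohexane-1-carbaldehyde
Conditions: i-Bu2AlH (1.1 equiv), CH2Cl2, −78 °C; aq. potassium sodium tartrate
Reagents that add atoms: none
Why: The aluminium hemiacetal of this hindered ester survives at −78 °C and gives the aldehyde on work-up (partial ester reduction) under non-basic conditions that do not epimerise C1.

Step 16
Reactants: 31 the aldehyde
Product: 32 (2S,6R)-2-[(E)-2-iodoethenyl]-1,1,6-trimethyl-3-methylidenecyclohexane
Conditions: CrCl2, CHI3, THF/dioxane, 0 °C to rt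
Reagents that add atoms: iodoform, IC(I)I
Why: Takai iodo-olefination converts α-branched aldehydes into (E)-vinyl iodides under non-basic conditions, so the allylic stereocentre is kept.

Step 17
Reactants: 20 the alkyne lactone; 32 the ring A vinyl iodide
Product: 34 the coupled (E,E)-diene lactone acetonide, via alkenylzirconocene 33 (not isolated)
Conditions: Cp2Zr(H)Cl (2.5 equiv), THF, rt to 45 °C; then 32, Pd(PPh3)4 (5 mol %), ZnCl2 (0.5 equiv), THF, rt
Reagents that add atoms: none
Why: Syn hydrozirconation, equilibrated with excess reagent, puts zirconium on the less hindered methyl-bearing alkyne carbon, and palladium-catalysed Negishi-type coupling with retention at both partners gives the (E,E)-diene.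

Step 18
Reactants: 34 the diene lactone acetonide
Product: 35 the diol lactone (free CH2OH on B1 and free tertiary OH on B6)
Conditions: PPTS (cat.), MeOH, 40 °C
Reagents that add atoms: none
Why: Mild acid-catalysed transketalisation removes the acetonide without isomerising the diene or the exocyclic methylene; no stereocentre is involved.

Step 19
Reactants: 35 the diol lactone
Product: 37 the target CNP0149035.2, via lactol 36 (not isolated)
Conditions: i-Bu2AlH (3.5 equiv), CH2Cl2, −78 °C; aq. potassium sodium tartrate
Reagents that add atoms: none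
Why: Half-reduction of the lactone gives the aluminium hemiacetal, and on work-up the strained eight-membered lactol opens to the hydroxypropyl group and the (Z)-enal with the geometry fixed in step 9.

**Compound list**
1 | 5-methoxy-2-methylbenzoic acid | Cc1ccc(OC)cc1C(=O)O | starting material
2 | (R)-2-(methoxymethyl)pyrrolidine | COC[C@H]1CCCN1 | starting material
3 | 5-methoxy-2-methylbenzoyl chloride | Cc1ccc(OC)cc1C(=O)Cl | intermediate
4 | (5-methoxy-2-methylphenyl)[(2R)-2-(methoxymethyl)pyrrolidin-1-yl]methanone | Cc1ccc(OC)cc1C(=O)N1CCC[C@@H]1COC | intermediate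
5 | 5-iodopent-2-yne | CC#CCCI | starting material
6 | potassium amide enolate of the 1,4-dihydrobenzamide | [K+].[O-]C(=C1C=C(OC)CC=C1C)N1CCC[C@@H]1COC | intermediate
7 | [(1R)-5-methoxy-2-methyl-1-(pent-3-yn-1-yl)cyclohexa-2,5-dien-1-yl][(2R)-2-(methoxymethyl)pyrrolidin-1-yl]methanone | CC#CCC[C@@]1(C(=O)N2CCC[C@@H]2COC)C=C(OC)CC=C1C | intermediate
8 | [(1R)-5-methoxy-2-methyl-1-(pent-3-yn-1-yl)cyclohexa-2,5-dien-1-yl]methanol | CC#CCC[C@@]1(CO)C=C(OC)CC=C1C | intermediate
9 | (5R)-5-(hydroxymethyl)-4-methyl-5-(pent-3-yn-1-yl)cyclohex-3-en-1-one | CC#CCC[C@@]1(CO)CC(=O)CC=C1C | intermediate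
10 | 3,4-epoxide of 9, oxirane on the face of CH2OH | CC#CCC[C@@]1(CO)CC(=O)C[C@@H]2O[C@]12C | intermediate
11 | (4S,5S)-4-hydroxy-5-(hydroxymethyl)-4-methyl-5-(pent-3-yn-1-yl)cyclohex-2-en-1-one | CC#CCC[C@@]1(CO)CC(=O)C=C[C@]1(C)O | intermediate
12 | (4aS,8aS)-2,2,8a-trimethyl-4a-(pent-3-yn-1-yl)-4a,5-dihydro-4H-1,3-benzodioxin-6(8aH)-one | CC#CCC[C@@]1(COC(C)(C)O2)CC(=O)C=C[C@@]12C | intermediate
13 | tert-butyl(3-iodopropoxy)dimethylsilane | CC(C)(C)[Si](C)(C)OCCCI | starting material
14 | lithium cross-conjugated dienolate of 12 | CC#CCC[C@@]1(COC(C)(C)O2)C=C([O-])C=C[C@@]12C.[Li+] | intermediate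
15 | (4aS,5S,8aS)-5-[3-(tert-butyldimethylsilyloxy)propyl] derivative of 12 | CC#CCC[C@@]1(COC(C)(C)O2)[C@H](CCCO[Si](C)(C)C(C)(C)C)C(=O)C=C[C@@]12C | intermediate
16 | 15 with the enone C=C reduced (saturated ketone, silyl ether) | CC#CCC[C@@]1(COC(C)(C)O2)[C@H](CCCO[Si](C)(C)C(C)(C)C)C(=O)CC[C@@]12C | intermediate
17 | (4aS,5S,8aS)-5-(3-hydroxypropyl)-2,2,8a-trimethyl-4a-(pent-3-yn-1-yl)tetrahydro-4H-1,3-benzodioxin-6(5H)-one | CC#CCC[C@@]1(COC(C)(C)O2)[C@H](CCCO)C(=O)CC[C@@]12C | intermediate
18 | 2-(diethoxyphosphoryl)propanoic acid | CCOP(=O)(OCC)C(C)C(=O)O | starting material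
19 | 2-(diethoxyphosphoryl)propanoate ester of 17 | CC#CCC[C@@]1(COC(C)(C)O2)[C@H](CCCOC(=O)C(C)P(=O)(OCC)OCC)C(=O)CC[C@@]12C | intermediate
20 | tricyclic (Z)-lactone: eight-membered enoate lactone from the B2 propyl oxygen to the alkylidene carbon on B3, acetonide and pentynyl retained | CC#CCC[C@@]1(COC(C)(C)O2)[C@H](CCCOC3=O)/C(=C3/C)CC[C@@]12C | intermediate
21 | 2-methylcyclohex-2-en-1-one | CC1=CCCCC1=O | starting material
22 | bromomagnesium enolate of (3R)-2,3-dimethylcyclohexanone | Br[Mg]OC1=C(C)[C@H](C)CCC1 | intermediate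
23 | (3R)-2,2,3-trimethylcyclohexan-1-one | O=C1CCC[C@@H](C)C1(C)C | intermediate
24 | lithium enolate of 23 | [Li+].[O-]C1=CCC[C@@H](C)C1(C)C | intermediate
25 | (3R)-2,2,3,6-tetramethylcyclohexan-1-one (C6 epimers) | CC1CC[C@@H](C)C(C)(C)C1=O | intermediate
26 | potassium enolate of 25 | [K+].[O-]C1=C(C)CC[C@@H](C)C1(C)C | intermediate
27 | (5R)-2,5,6,6-tetramethylcyclohex-1-en-1-yl trifluoromethanesulfonate | CC1=C(OS(=O)(=O)C(F)(F)F)C(C)(C)[C@H](C)CC1 | intermediate
28 | methyl (5R)-2,5,6,6-tetramethylcyclohex-1-ene-1-carboxylate | COC(=O)C1=C(C)CC[C@@H](C)C1(C)C | intermediate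
29 | lithium exocyclic dienolate of 28 | C=C1CC[C@@H](C)C(C)(C)C1=C([O-])OC.[Li+] | intermediate
30 | methyl (1S,3R)-2,2,3-trimethyl-6-methylidenecyclohexane-1-carboxylate | C=C1CC[C@@H](C)C(C)(C)[C@H]1C(=O)OC | intermediate
31 | (1S,3R)-2,2,3-trimethyl-6-methylidenecyclohexane-1-carbaldehyde | C=C1CC[C@@H](C)C(C)(C)[C@H]1C=O | intermediate
32 | (2S,6R)-2-[(E)-2-iodoethenyl]-1,1,6-trimethyl-3-methylidenecyclohexane | C=C1CC[C@@H](C)C(C)(C)[C@H]1/C=C/I | intermediate
33 | alkenylzirconocene chloride from 20 (Zr on the methyl-bearing carbon, trans to the chain) | C/C(=C\CC[C@@]1(COC(C)(C)O2)[C@H](CCCOC3=O)/C(=C3/C)CC[C@@]12C)[Zr](Cl)(C4C=CC=C4)C4C=CC=C4 | intermediate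
34 | coupled (E,E)-diene lactone acetonide | C=C1CC[C@@H](C)C(C)(C)[C@H]1/C=C/C(C)=C/CC[C@@]1(COC(C)(C)O2)[C@H](CCCOC3=O)/C(=C3/C)CC[C@@]12C | intermediate
35 | diol lactone (34 without the acetonide) | C=C1CC[C@@H](C)C(C)(C)[C@H]1/C=C/C(C)=C/CC[C@@]1(CO)[C@H](CCCOC2=O)/C(=C2/C)CC[C@]1(C)O | intermediate
36 | eight-membered lactol of 35 | C=C1CC[C@@H](C)C(C)(C)[C@H]1/C=C/C(C)=C/CC[C@@]1(CO)[C@H](CCCOC2O)/C(=C2/C)CC[C@]1(C)O | intermediate
37 | CNP0149035.2 | C=C1CC[C@@H](C)C(C)(C)[C@H]1/C=C/C(C)=C/CC[C@@]1(CO)[C@H](CCCO)/C(=C(/C)C=O)CC[C@]1(C)O | target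

**Summary**
Total steps: 19. Longest linear sequence: 12 (steps 1–9 and 17–19); the ring A branch is steps 10–16.

**Steps most likely to fail and fallbacks**

Step 3 (reduction of the very hindered amide next to the quaternary centre). The fallback drops the auxiliary; it sets out from 1 (with 5) and comes back at 11. Birch reductive alkylation of the free acid 1 (Li, NH3/THF, −78 °C; then 5) gives the racemic 5-methoxy-2-methyl-1-(pent-3-yn-1-yl)cyclohexa-2,5-diene-1-carboxylic acid F1. LiAlH4 in THF gives the racemic dienol ether alcohol F2, and 1 M HCl gives the racemic keto alcohol F3. Epoxidation with VO(Oi-Pr)3, a chiral C2-symmetric bishydroxamic acid ligand and cumene hydroperoxide in toluene is run as a kinetic resolution of the homoallylic alcohol, so that only the (5R)-enantiomer becomes 10; DBU then gives 11, and the (5S)-enantiomer of F3 is recovered. The yield ceiling is 50 %.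

Step 6 (slow alkylation with an unactivated iodide and substrate-controlled face selectivity at B2). The fallback uses a π-allyl electrophile under catalyst control; it sets out from 12 and comes back at 17. The lithium dienolate 14 is O-acylated with allyl chloroformate to the allyl enol carbonate F4. Pd2(dba)3 with a chiral phosphinooxazoline ligand, chosen to reinforce delivery anti to the pentynyl group, effects decarboxylative allylation to the α′-allyl enone F5. [(Ph3P)CuH]6 with water gives the allyl ketone F6, and 9-BBN followed by NaBO3 hydroborates the terminal alkene (faster than the hindered ketone and the internal alkyne) to give 17.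

Step 9 (eight-membered ring closure onto a hindered ketone to a tetrasubstituted alkene, with possible B2 epimerisation by base). The fallback is a non-basic aldol-then-dehydration sequence; it sets out from 17 and comes back at 20. Acylation with 2-bromopropanoyl bromide and pyridine gives the 2-bromopropanoate ester F7. SmI2 in THF at −78 °C under high dilution closes the ring by a samarium Reformatsky addition to the B3 ketone, giving the β-hydroxy lactone F8. Martin sulfurane in CH2Cl2 dehydrates the tertiary alcohol towards the acidic α-hydrogen, and the ring again allows only the (Z)-alkene, giving 20.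

**Further compounds**
F1 | step 3 | racemic 5-methoxy-2-methyl-1-(pent-3-yn-1-yl)cyclohexa-2,5-diene-1-carboxylic acid | CC#CCCC1(C(=O)O)C=C(OC)CC=C1C
F2 | step 3 | racemic [5-methoxy-2-methyl-1-(pent-3-yn-1-yl)cyclohexa-2,5-dien-1-yl]methanol | CC#CCCC1(CO)C=C(OC)CC=C1C
F3 | step 3 | racemic 5-(hydroxymethyl)-4-methyl-5-(pent-3-yn-1-yl)cyclohex-3-en-1-one | CC#CCCC1(CO)CC(=O)CC=C1C
F4 | step 6 | allyl enol carbonate of 12 (carbonate on the B3 oxygen, B2=B3 and B4=B5 double bonds) | CC#CCC[C@@]1(COC(C)(C)O2)C=C(OC(=O)OCC=C)C=C[C@@]12C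
F5 | step 6 | α′-allyl enone (allyl on B2, trans to pentynyl) | CC#CCC[C@@]1(COC(C)(C)O2)[C@H](CC=C)C(=O)C=C[C@@]12C
F6 | step 6 | allyl ketone (F5 with the enone C=C reduced) | CC#CCC[C@@]1(COC(C)(C)O2)[C@H](CC=C)C(=O)CC[C@@]12C
F7 | step 9 | 2-bromopropanoate ester of 17 | CC#CCC[C@@]1(COC(C)(C)O2)[C@H](CCCOC(=O)C(C)Br)C(=O)CC[C@@]12C
F8 | step 9 | eight-membered β-hydroxy lactone (tertiary OH on B3) | CC#CCC[C@@]1(COC(C)(C)O2)[C@@H]3CCCOC(=O)C(C)C3(O)CC[C@@]12C
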